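We have 3 questions, one for each flask, and one slope on a logarithmic scale answers them.

common to all: solid substrate 0.10 M

| run | partner | remark | time |
|---|---|---|---|
| Sunday's | 0.039 M | run made earlier |  |
| Tuesday's | 0.084 M | run made earlier |  |
| Saturday's | 0.11 M | run made earlier |  |
| grey | 0.0500 M |  | 15 h |
| violet | 0.100 M |  | 15 h |
| ochre | 0.150 M |  | 15 h |

| run | time / h | double product / % | solid substrate / % |
|---|---|---|---|
| Sunday's | 1.33 | 0 | 94.0 |
| Sunday's | 3.00 | 0 | 89.5 |
| Sunday's | 6.00 | 0.3 | 85.5 |
| Sunday's | 15.0 | 1.5 | 79.9 |
| Tuesday's | 4.00 | 1.3 | 87.6 |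
| Tuesday's | 8.00 | 1.6 | 79.8 |
| Tuesday's | 12.0 | 3.9 | 77.1 |
| Tuesday's | 15.0 | 4.3 | 73.6 |
| Saturday's | 4.00 | 0 | 85.8 |
| Saturday's | 8.00 | 3.0 | 80.0 |
| Saturday's | 12.0 | 4.8 | 73.2 |
| Saturday's | 15.0 | 7.2 | 70.0 |

(each reading ± 0.5 percentage points)

1. amount of double product at the end, in percent of the solid substrate charged, for each flask in turn (grey, violet, ochre)

- solid, in amounts per volume of the solution: solid substrate
- at the start none of the solid substrate is in solution

Two readings seem not to go together. From Sunday's run to Saturday's, [partner] rises 2.82-fold. At 15.0 h Sunday's run is short of 20.1% of its solid substrate and Saturday's of 30.0%, and the ratio of these two, 1.49, is less than the rise in [partner]. Yet double product grows 4.80-fold, more than [partner] does.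

Logarithms clear this up. We take the apparent order in partner, the slope of the logarithm of an amount at a fixed time against the logarithm of [partner]. For double product it is 1.51, and for the solid loss 0.386. They differ by 1.13, close to the one power that a further partner on the way to double product would add. So the two readings can stand together. The slope is soft, though, since Sunday's 1.5% carries a scatter of 0.5 percentage points.

Starting from Tuesday's 4.3% at 0.084 M, our own reckoning gives 1.96%, 5.60% and 10.3%. The forecast, holding that “it should depend on partner more steeply than first order”, gives 2%, 5.8% and 12%, so for ochre it stands higher than we do.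

The flasks give 2.04%, 6.14% and 10.7%, and ochre ends below the forecast's 12%.

    starting material + partner → first product (k = 4.30 × 10⁻⁴ M⁻¹ s⁻¹)
    partner + first product → double product (k = 2.90 × 10⁻⁴ M⁻¹ s⁻¹)
    partner + double product → triple product (k = 8.10 × 10⁻⁶ M⁻¹ s⁻¹)
    partner + triple product ⇌ tetra adduct (K = 17.0 M⁻¹, k = 2.80 × 10⁻⁴ M⁻¹ s⁻¹)
    solid substrate ⇌ starting material, rate k5*(cs5 - [starting material]) while solid is left; crystals form when [starting material] > cs5 (solubility = 13.0 mM, k = 1.40 × 10⁻⁴ s⁻¹)
    double product ⇌ isomer of the product (K = 0.310, k = 5.70 × 10⁻⁵ s⁻¹)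

From grey to ochre these results have a slope of 1.51, and our 1.51 carried from violet's result puts ochre at 11.3%. In grey at 15.0 h, first product is still made 2.25 times faster than it is used up, each step taken net, and its half-life by the step to double product, 18 h, is longer than the run. Grey ends with first product at 7.66%, more than its double product at 2.04%.

Readings and results come from a simulation for an exercise, noise included.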